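The cyclohexene is numbered as a shikimate: C1 bears CO2Me, C2 is the alkene CH, C3/C4/C5 carry acetate, propanoate and 2-methylbutanoate, and C6 is CH2. The ring is cut at C1, the only ring carbon with a carbon substituent and no stereocentre. Without C1 the ring is a cyclopentanone (C2 ketone, C3–C5 oxygenated, C6 CH2), available from the enantiopure cyclopentenone acetonide 1 by trans conjugate hydroxylation and acylation. In the key step methyl diazoacetate inserts its CH(CO2Me) carbon into the C2–C6 bond, so the five-membered ring grows to the six-membered β-keto ester with C3–C5 untouched. Enol triflate reduction then gives the C1=C2 enoate, and an orthoester relay separates O3 from O4.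

Key step: step 3

Assumption: enone 1 (the (3aS,6aS) antipode), (R)-2-methylbutanoic acid 4 and methyl diazoacetate 7 are bought as such; 7 is handled as a cold CH2Cl2 solution.

Step 1
Reactants: 1 (3aS,6aS)-2,2-dimethyl-3a,6a-dihydro-4H-cyclopenta[d][1,3]dioxol-4-one
Product: 3 (3aS,6R,6aS)-6-hydroxy-2,2-dimethyltetrahydro-4H-cyclopenta[d][1,3]dioxol-4-one, via β-boryl ketone 2 (not isolated)
Conditions: B2pin2, CuCl/Xantphos (5 mol%), NaOt-Bu (10 mol%), MeOH (2 equiv), THF, 0 °C to rt; then NaBO3·4H2O, THF/H2O, 0 °C to rt
Reagents that add atoms: sodium perborate, [Na+].[O-]OB=O (oxygen of the new hydroxyl); bis(pinacolato)diboron, CC1(C)OB(OC1(C)C)B1OC(C)(C)C(C)(C)O1 (Bpin of intermediate 2 only, replaced by OH in 3)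
Why: Copper-catalysed conjugate borylation of the enone followed by C–B oxidation with retention should give the β-hydroxy ketone; the Cu–Bpin species adds to the convex face, anti to the cis-fused dioxolane, which sets the new C–O bond (future C5) trans to O4, and perborate is mild enough to spare the dehydration-prone product.

Step 2
Reactants: 3 (3aS,6R,6aS)-6-hydroxy-2,2-dimethyltetrahydro-4H-cyclopenta[d][1,3]dioxol-4-one; 4 (R)-2-methylbutanoic acid
Product: 6 (3aS,4R,6aS)-2,2-dimethyl-6-oxotetrahydro-4H-cyclopenta[d][1,3]dioxol-4-yl (2R)-2-methylbutanoate, via (R)-2-methylbutanoyl chloride 5 (not isolated)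
Conditions: 4, (COCl)2, cat. DMF, CH2Cl2, 0 °C to rt, evaporate; then 3, pyridine, CH2Cl2, −20 to 0 °C
Reagents that add atoms: oxalyl chloride, O=C(Cl)C(=O)Cl (Cl of intermediate 5 only; none of its atoms remain in 6)
Why: Acylation of a secondary alcohol with an acid chloride made in the flask, under the weak base pyridine at low temperature, should avoid E1cB loss of the new β-acyloxy group and ketene-mediated racemisation of the acyl α-centre; no stereocentre is formed or touched.

Step 3
Reactants: 6 (3aS,4R,6aS)-2,2-dimethyl-6-oxotetrahydro-4H-cyclopenta[d][1,3]dioxol-4-yl (2R)-2-methylbutanoate; 7 methyl diazoacetate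
Product: 9 methyl (3S,4S,5R)-3,4-(isopropylidenedioxy)-5-[(2R)-2-methylbutanoyloxy]-2-oxocyclohexane-1-carboxylate, via diazonium alkoxide betaine 8 (not isolated)
Conditions: 7 (1.5 equiv), BF3·OEt2 (1.2 equiv), CH2Cl2, −40 to 0 °C
Reagents that add atoms: none
Why: BF3 activates the ketone, the diazo carbon of 7 adds to give the β-diazonio alkoxide 8 (held as its BF3 adduct), and a 1,2-shift of the ring CH2 (future C6) from the carbinol carbon (future C2) to the diazonium carbon (future C1) with loss of N2 enlarges the cyclopentanone to the cyclohexanone β-keto ester. The closest known reaction type is the Lewis acid-promoted diazoacetate homologation of cyclic ketones (Tiffeneau–Demjanov-type ring enlargement, Büchner–Curtius–Schlotterbeck reaction). No ring is closed by cyclisation; the six-membered ring arises from the five-membered one by insertion of one carbon into the C(=O)–CH2 bond. The only new stereocentre, C1, is epimerisable and largely enolised and is erased in step 4, while C3, C4, C5 and the side-chain centre are not touched and C3 stays cis-fused to the dioxolane. The step needs migration of CH2 in preference to the oxygen-bearing C3, which the electron-withdrawing acetal oxygen and the higher substitution of C3 should secure, and the enolised β-keto ester should resist a second homologation.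

Step 4
Reactants: 9 methyl (3S,4S,5R)-3,4-(isopropylidenedioxy)-5-[(2R)-2-methylbutanoyloxy]-2-oxocyclohexane-1-carboxylate
Product: 10 methyl (3S,4S,5R)-3,4-(isopropylidenedioxy)-5-[(2R)-2-methylbutanoyloxy]-2-[(trifluoromethanesulfonyl)oxy]cyclohex-1-ene-1-carboxylate
Conditions: Tf2O, i-Pr2NEt, CH2Cl2, −78 °C
Reagents that add atoms: triflic anhydride, O=S(=O)(OS(=O)(=O)C(F)(F)F)C(F)(F)F
Why: O-Sulfonylation of the enolised β-keto ester (enol triflate formation) should give the conjugated C1=C2 triflate because only the doubly activated C1–H is removed by the hindered amine at low temperature; no stereocentre is formed and C1 becomes sp2.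

Step 5
Reactants: 10 methyl (3S,4S,5R)-3,4-(isopropylidenedioxy)-5-[(2R)-2-methylbutanoyloxy]-2-[(trifluoromethanesulfonyl)oxy]cyclohex-1-ene-1-carboxylate
Product: 11 methyl 3,4-O-isopropylidene-5-O-[(2R)-2-methylbutanoyl]shikimate
Conditions: Pd(OAc)2 (5 mol%), PPh3 (10 mol%), HCO2H, n-Bu3N, DMF, 60 °C
Reagents that add atoms: none
Why: Palladium-catalysed formate reduction of an enol triflate (oxidative addition, formate decarboxylation to Pd–H, reductive elimination) should replace OTf by H and leave the C1=C2 enoate under nearly neutral conditions that spare the acetonide, the esters and all stereocentres.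

Step 6
Reactants: 11 methyl 3,4-O-isopropylidene-5-O-[(2R)-2-methylbutanoyl]shikimate
Product: 12 methyl 5-O-[(2R)-2-methylbutanoyl]shikimate (methyl (3R,4R,5R)-3,4-dihydroxy-5-[(2R)-2-methylbutanoyloxy]cyclohex-1-ene-1-carboxylate)
Conditions: TFA/H2O (9:1), CH2Cl2, 0 °C
Reagents that add atoms: none
Why: Acid hydrolysis of the isopropylidene acetal should release the cis-3,4-diol faster than the esters hydrolyse or migrate in cold aqueous acid; no stereocentre is touched.

Step 7
Reactants: 12 methyl 5-O-[(2R)-2-methylbutanoyl]shikimate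
Product: 14 methyl 3-O-acetyl-5-O-[(2R)-2-methylbutanoyl]shikimate, via cyclic orthoacetate 13 (not isolated)
Conditions: MeC(OMe)3, CSA (cat.), CH2Cl2, rt; then 80% aq. AcOH, rt
Reagents that add atoms: trimethyl orthoacetate, CC(OC)(OC)OC (acetyl carbons; also the OMe of 13); water, O (carbonyl oxygen of the acetate)
Why: Cyclic orthoester formation on the cis-diol and mild acid opening through the dioxolan-2-ylium and hemi-orthoester should, by the stereoelectronic rule for cis-fused orthoesters on six-membered rings, leave the ester on the pseudoaxial allylic O3 and free the equatorial 4-OH; the orthoester carbon is an epimer mixture that disappears, and the ring stereocentres are untouched.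

Step 8
Reactants: 14 methyl 3-O-acetyl-5-O-[(2R)-2-methylbutanoyl]shikimate
Product: 15 methyl (3R,4S,5R)-3-acetoxy-5-[(2R)-2-methylbutanoyloxy]-4-(propanoyloxy)cyclohex-1-ene-1-carboxylate
Conditions: EtCOCl, pyridine, CH2Cl2, −20 to 0 °C
Reagents that add atoms: propanoyl chloride, CCC(=O)Cl
Why: Acylation of the remaining equatorial secondary alcohol with an acid chloride and pyridine at low temperature should be faster than base-mediated O3-to-O4 acetyl migration; no stereocentre is affected.

Compound list

1 | (3aS,6aS)-2,2-dimethyl-3a,6a-dihydro-4H-cyclopenta[d][1,3]dioxol-4-one | O=C1[C@H]2OC(C)(C)O[C@H]2C=C1 | starting material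
2 | (3aS,6R,6aS)-2,2-dimethyl-6-(4,4,5,5-tetramethyl-1,3,2-dioxaborolan-2-yl)tetrahydro-4H-cyclopenta[d][1,3]dioxol-4-one (β-boryl ketone, Bpin trans to the dioxolane, not isolated) | O=C1[C@H]2OC(C)(C)O[C@H]2[C@H](B3OC(C)(C)C(C)(C)O3)C1 | intermediate
3 | (3aS,6R,6aS)-6-hydroxy-2,2-dimethyltetrahydro-4H-cyclopenta[d][1,3]dioxol-4-one (OH trans to the dioxolane) | O=C1[C@H]2OC(C)(C)O[C@H]2[C@H](O)C1 | intermediate
4 | (R)-2-methylbutanoic acid | CC[C@@H](C)C(=O)O | starting material
5 | (R)-2-methylbutanoyl chloride (not isolated) | CC[C@@H](C)C(=O)Cl | intermediate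
6 | (3aS,4R,6aS)-2,2-dimethyl-6-oxotetrahydro-4H-cyclopenta[d][1,3]dioxol-4-yl (2R)-2-methylbutanoate | O=C1[C@H]2OC(C)(C)O[C@H]2[C@H](OC(=O)[C@H](C)CC)C1 | intermediate
7 | methyl diazoacetate | COC(=O)C=[N+]=[N-] | starting material
8 | diazonium alkoxide betaine from addition of 7 to the ketone of 6 (BF3-bound in the flask, new centres undefined, not isolated) | [O-]C1(C([N+]#N)C(=O)OC)[C@H]2OC(C)(C)O[C@H]2[C@H](OC(=O)[C@H](C)CC)C1 | intermediate
9 | methyl (3S,4S,5R)-3,4-(isopropylidenedioxy)-5-[(2R)-2-methylbutanoyloxy]-2-oxocyclohexane-1-carboxylate (C1 epimers/enol) | O=C1[C@H]2OC(C)(C)O[C@H]2[C@H](OC(=O)[C@H](C)CC)CC1C(=O)OC | intermediate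
10 | methyl (3S,4S,5R)-3,4-(isopropylidenedioxy)-5-[(2R)-2-methylbutanoyloxy]-2-[(trifluoromethanesulfonyl)oxy]cyclohex-1-ene-1-carboxylate | COC(=O)C1=C(OS(=O)(=O)C(F)(F)F)[C@H]2OC(C)(C)O[C@H]2[C@H](OC(=O)[C@H](C)CC)C1 | intermediate
11 | methyl 3,4-O-isopropylidene-5-O-[(2R)-2-methylbutanoyl]shikimate ((3R,4S,5R) ring) | COC(=O)C1=C[C@H]2OC(C)(C)O[C@H]2[C@H](OC(=O)[C@H](C)CC)C1 | intermediate
12 | methyl 5-O-[(2R)-2-methylbutanoyl]shikimate (methyl (3R,4R,5R)-3,4-dihydroxy-5-[(2R)-2-methylbutanoyloxy]cyclohex-1-ene-1-carboxylate) | COC(=O)C1=C[C@@H](O)[C@@H](O)[C@H](OC(=O)[C@H](C)CC)C1 | intermediate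
13 | methyl 3,4-O-(1-methoxyethylidene)-5-O-[(2R)-2-methylbutanoyl]shikimate (cyclic orthoacetate, epimers at the orthoester carbon, not isolated) | COC(=O)C1=C[C@H]2OC(C)(OC)O[C@H]2[C@H](OC(=O)[C@H](C)CC)C1 | intermediate
14 | methyl (3R,4S,5R)-3-acetoxy-4-hydroxy-5-[(2R)-2-methylbutanoyloxy]cyclohex-1-ene-1-carboxylate | COC(=O)C1=C[C@@H](OC(C)=O)[C@@H](O)[C@H](OC(=O)[C@H](C)CC)C1 | intermediate
15 | methyl (3R,4S,5R)-3-acetoxy-5-[(2R)-2-methylbutanoyloxy]-4-(propanoyloxy)cyclohex-1-ene-1-carboxylate | COC(=O)C1=C[C@@H](OC(C)=O)[C@@H](OC(=O)CC)[C@H](OC(=O)[C@H](C)CC)C1 | target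

Total step count: 8. Longest linear sequence: 8 steps (1 to 15).

Steps most likely to fail

Step 3 (key step). The oxygen-bearing carbon C3 may migrate in place of CH2, or the Lewis acid may strip the acetonide or provoke loss of the β-acyloxy group before insertion is complete. The fallback is a two-stage homologation without Lewis acid. It sets out from 6: methyl diazoacetate 7 is deprotonated with LDA (THF, −78 °C) and added to the ketone, and a cold acetic acid quench should give the α-diazo-β-hydroxy ester F1. Rh2(OAc)4 (1 mol%, CH2Cl2, rt) should then convert F1, through the rhodium carbenoid and a 1,2-shift of the ring CH2, into β-keto ester 9, where the route is rejoined.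

Step 7. The orthoester may open with incomplete regiocontrol, or the axial O3 acetate may migrate to the free equatorial O4 before step 8. The fallback reverses the order of the two acylations and relies on the complementary tin rule. It sets out from diol 12: Bu2SnO (toluene, reflux, water removal) should give the stannylene acetal F2, in which the equatorial O4 is the more nucleophilic oxygen. EtCOCl (CH2Cl2, 0 °C) should then give the 4-propanoate F3 with O3 free. Ac2O in pyridine acetylates O3 and leads directly to target 15.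

Step 2. The new β-acyloxy group may be lost by E1cB elimination (reversion to enone 1) during acylation or on handling of 6. The fallback masks the oxygen and brings in the acyl group only after the ring is six-membered. It sets out from 3: TBSCl, imidazole, DMF should give the silyl ether F4. The same diazoacetate insertion (7, BF3·OEt2, CH2Cl2) gives the silylated β-keto ester F5, Tf2O/i-Pr2NEt gives the enol triflate F6, and Pd(OAc)2/PPh3/HCO2H/n-Bu3N gives the silylated enoate F7. TBAF/AcOH in THF should then release methyl 3,4-O-isopropylidene shikimate F8. Esterification of F8 with 4 (DCC, cat. DMAP, CH2Cl2), now on an alcohol with no β-carbonyl, returns to 11.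

Further compounds
F1 | step 3 | α-diazo-β-hydroxy ester from addition of lithiated 7 to the ketone of 6 (carbinol configuration undefined) | OC1(C(=[N+]=[N-])C(=O)OC)[C@H]2OC(C)(C)O[C@H]2[C@H](OC(=O)[C@H](C)CC)C1
F2 | step 7 | 3,4-O-dibutylstannylene acetal of 12 | COC(=O)C1=C[C@H]2O[Sn](CCCC)(CCCC)O[C@H]2[C@H](OC(=O)[C@H](C)CC)C1
F3 | step 7 | methyl 5-O-[(2R)-2-methylbutanoyl]-4-O-propanoylshikimate | COC(=O)C1=C[C@@H](O)[C@@H](OC(=O)CC)[C@H](OC(=O)[C@H](C)CC)C1
F4 | step 2 | tert-butyldimethylsilyl ether of 3 | O=C1[C@H]2OC(C)(C)O[C@H]2[C@H](O[Si](C)(C)C(C)(C)C)C1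
F5 | step 2 | ring-expanded β-keto ester from F4 (silyl analogue of 9, C1 epimers/enol) | O=C1[C@H]2OC(C)(C)O[C@H]2[C@H](O[Si](C)(C)C(C)(C)C)CC1C(=O)OC
F6 | step 2 | enol triflate of F5 (silyl analogue of 10) | COC(=O)C1=C(OS(=O)(=O)C(F)(F)F)[C@H]2OC(C)(C)O[C@H]2[C@H](O[Si](C)(C)C(C)(C)C)C1
F7 | step 2 | methyl 5-O-(tert-butyldimethylsilyl)-3,4-O-isopropylideneshikimate | COC(=O)C1=C[C@H]2OC(C)(C)O[C@H]2[C@H](O[Si](C)(C)C(C)(C)C)C1
F8 | step 2 | methyl 3,4-O-isopropylideneshikimate | COC(=O)C1=C[C@H]2OC(C)(C)O[C@H]2[C@H](O)C1
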